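**Plan**
Retrosynthesis: first the two benzyl–O bonds of a bis(benzyl) ether of the target are cut (catechol mask), then the C6–C7 bond of the docosyl chain (numbered from the ester oxygen), then the carboxylate O–C1 bond of a hex-5-enyl ester.
Feature used: C6 and C7 lie in an unbranched run of CH2 groups, C6 being five methylenes from the ester oxygen and remote from the benzene ring and its oxygens on C2 and C3, so C5–C6 can be drawn as a terminal CH=CH2 and C7 as the CH2I carbon of a C16 iodide.
Forward order: the carboxylate of 2,3-dihydroxybenzoic acid is alkylated with 6-bromohex-1-ene and both phenols are benzylated.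
A nickel hydride anti-Markovnikov hydroalkylation of the alkene with 1-iodohexadecane then joins C6 to C7 and completes the C22 chain in one C(sp3)–C(sp3) bond formation at the final oxidation level.
Hydrogenolysis of the two benzyl ethers frees the catechol and gives the target.
Stereochemistry: the target has no stereocentre and no stereogenic double bond; the selectivities to control are carboxylate versus phenol alkylation (step 1) and linear versus branched coupling (step 3).

Key step: step 3

Step 1
Reactants: 1 2,3-dihydroxybenzoic acid; 2 6-bromohex-1-ene
Product: 3 hex-5-en-1-yl 2,3-dihydroxybenzoate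
Conditions: KHCO3 (1.2 equiv), 2 (1.1 equiv), DMF, 50 °C
Reagents that add atoms: none
Why: Chemoselective SN2 O-alkylation of a carboxylate (ester formation by alkylation), because hydrogen carbonate deprotonates only the carboxylic acid, so both phenols stay protonated and the primary bromide should be attacked by the carboxylate alone.

Step 2
Reactants: 3 hex-5-en-1-yl 2,3-dihydroxybenzoate
Product: 4 hex-5-en-1-yl 2,3-bis(benzyloxy)benzoate
Conditions: BnBr (2.5 equiv), K2CO3 (3 equiv), DMF, 60 °C
Reagents that add atoms: benzyl bromide, BrCc1ccccc1
Why: Williamson ether synthesis, in which carbonate in warm DMF generates both phenoxides (including the hydrogen-bonded one at C2) for SN2 benzylation, while the alkyl ester and the terminal alkene are inert.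

Step 3
Reactants: 4 hex-5-en-1-yl 2,3-bis(benzyloxy)benzoate; 5 1-iodohexadecane
Product: 6 docosyl 2,3-bis(benzyloxy)benzoate
Conditions: NiBr2·diglyme (10 mol%), 4,4'-di-tert-butyl-2,2'-bipyridine (12 mol%), (EtO)2MeSiH (2.5 equiv), Na2CO3 (3 equiv), 5 (2 equiv), DMA, 30 °C, Ar
Reagents that add atoms: none
Why: A bipyridine–nickel(I) hydride, formed from the nickel(II) precatalyst, the silane and carbonate, inserts the terminal alkene of 4 with nickel on the unsubstituted CH2 carbon; the primary alkylnickel takes up the hexadecyl group of 5 by iodine atom abstraction and radical rebound, and reductive elimination from the dialkylnickel(III) species forms the C(sp3)–C(sp3) bond and returns nickel(I). The closest known reaction type is the nickel hydride catalysed anti-Markovnikov reductive hydroalkylation of unactivated terminal alkenes with primary alkyl iodides, which runs near room temperature and tolerates esters and ethers. No ring is closed and no stereocentre is formed. The step needs linear regioselectivity, and cross-coupling in preference to alkene reduction, alkene isomerisation and iodide homocoupling. The monosubstituted alkene should secure the first, since secondary alkylnickel isomers reached by chain walking revert and couple more slowly than the primary one, and the four methylenes between alkene and ester oxygen keep nickel away from a β-acyloxy position; an excess of the cheap iodide 5 should secure the second. The benzyl ethers keep the acidic, nickel-chelating catechol out of the reaction.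

Step 4
Reactants: 6 docosyl 2,3-bis(benzyloxy)benzoate
Product: 7 Gentiside J (docosyl 2,3-dihydroxybenzoate)
Conditions: H2 (1 atm), 10% Pd/C, EtOAc/THF, rt
Reagents that add atoms: none
Why: Heterogeneous catalytic hydrogenolysis of the two aryl benzyl ethers, which should cleave the benzylic C–O bonds under conditions that leave the alkyl benzoate ester, the arene and the saturated chain untouched.

**Compound list**
1 | 2,3-dihydroxybenzoic acid | OC(=O)c1cccc(O)c1O | starting material
2 | 6-bromohex-1-ene | BrCCCCC=C | starting material
3 | hex-5-en-1-yl 2,3-dihydroxybenzoate | C=CCCCCOC(=O)c1cccc(O)c1O | intermediate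
4 | hex-5-en-1-yl 2,3-bis(benzyloxy)benzoate | C=CCCCCOC(=O)c1cccc(OCc2ccccc2)c1OCc1ccccc1 | intermediate
5 | 1-iodohexadecane | CCCCCCCCCCCCCCCCI | starting material
6 | docosyl 2,3-bis(benzyloxy)benzoate | CCCCCCCCCCCCCCCCCCCCCCOC(=O)c1cccc(OCc2ccccc2)c1OCc1ccccc1 | intermediate
7 | Gentiside J (docosyl 2,3-dihydroxybenzoate) | CCCCCCCCCCCCCCCCCCCCCCOC(=O)c1cccc(O)c1O | target

Total step count: 4
Longest linear sequence: 4 steps (1 → 3 → 4 → 6 → 7)

**Steps most likely to fail**

Step 3. Chain-walking isomerisation or simple hydrogenation of the alkene, or reduction and homocoupling of the iodide, may outrun the cross-coupling. The fallback sets out from 4 and keeps the same bond but uses a two-electron palladium pathway with a preformed alkylborane. Hydroboration of 4 with 9-BBN-H (THF, 0 °C to rt) should give 6-(9-borabicyclo[3.3.1]nonan-9-yl)hexyl 2,3-bis(benzyloxy)benzoate F1. An alkyl–alkyl Suzuki–Miyaura coupling of this borane with 1-bromohexadecane (Pd(OAc)2, PCy3, K3PO4·H2O, THF, rt) should then give 6, where the route is rejoined.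

Step 4. Hydrogenolysis may stall through poisoning of the palladium surface by traces of iodide or nickel carried over from step 3, or through poor solubility of the waxy C22 ester. The freed catechol may also oxidise in air during filtration from the catalyst. The fallback sets out from 6 and replaces hydrogenolysis by a non-reductive Lewis-acid dealkylation: BCl3 with pentamethylbenzene as cation scavenger (CH2Cl2, −78 °C) should cleave both aryl benzyl ethers while sparing the alkyl ester and give 7 directly. This fallback makes no new compound, F0.

Step 1. Chemoselectivity may be lost, with alkylation at the C3 phenol oxygen competing with the carboxylate, or the alkylation may be sluggish. The fallback sets out from 1 and protects first. Exhaustive benzylation (BnBr, K2CO3, DMF, 60 °C) should give benzyl 2,3-bis(benzyloxy)benzoate F2. Saponification (NaOH, MeOH/THF/H2O, then acid) should give 2,3-bis(benzyloxy)benzoic acid F3. Steglich esterification with hex-5-en-1-ol (EDC·HCl, DMAP, CH2Cl2, rt) should then give 4, where the route is rejoined without passing through 3.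

**Further compounds**
F1 | step 3 | 6-(9-borabicyclo[3.3.1]nonan-9-yl)hexyl 2,3-bis(benzyloxy)benzoate | O=C(OCCCCCCB1C2CCCC1CCC2)c1cccc(OCc2ccccc2)c1OCc1ccccc1
F0 | step 4 | none | none
F2 | step 1 | benzyl 2,3-bis(benzyloxy)benzoate | O=C(OCc1ccccc1)c1cccc(OCc2ccccc2)c1OCc1ccccc1
F3 | step 1 | 2,3-bis(benzyloxy)benzoic acid | OC(=O)c1cccc(OCc2ccccc2)c1OCc1ccccc1
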